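**Retrosynthetic overview**

- The target is a tris-phenol/diol, unmasked last from a tri-O-benzyl, 7-O-TBS precursor (fluoride, then H2/Pd-C).
- The tetrahydrofuran ring (C7'–O–C9 bond) comes from a stereoconvergent SN1 cycloetherification of a 7'-hydroxy-1,4-diol, which places the aryl trans to the C8' CH2OH.
- That triol comes from LiAlH4 opening of a trans-α,β-disubstituted γ-butyrolactone; its C8'–C7' bond is made by a lactone-enolate aldol with 3,4-bis(benzyloxy)benzaldehyde (sets C8').
- The β-substituted lactone comes from an L-proline cross-aldol of methyl 4-oxobutanoate with O-benzylvanillin (sets C7 and C8), followed by NaBH4 reduction and lactonisation.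
- Ring order: the γ-butyrolactone is formed first as a temporary template and opened; the tetrahydrofuran is formed second and is the only ring kept.

Assumption: lignan numbering is used (C7/C8/C9 on the guaiacyl half, C7'/C8'/C9' on the catechol half). From the SMILES the target is 7R, 8R, 7'S, 8'R, i.e. a 2,3-trans-3,4-cis oxolane with an anti C7/C8 relationship. Compounds 1, 2 and 6 are taken as purchasable.

**Route**

Step 1
Reactants: 1 methyl 4-oxobutanoate; 2 4-(benzyloxy)-3-methoxybenzaldehyde
Product: 3 methyl (3S,4R)-4-[4-(benzyloxy)-3-methoxyphenyl]-3-formyl-4-hydroxybutanoate (not isolated)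
Conditions: L-proline (30 mol%), DMF, 4 °C, 1 (2 equiv) added slowly by syringe pump, 48 h
Reagents that add atoms: none
Why: Proline enamine cross-aldol (List–Houk transition state); the (E)-enamine of 1 attacks the Re face of 2 to give the anti adduct, setting C7 (R) and C8 in one step.

Step 2
Reactants: 3
Product: 4 (4R)-4-{(R)-[4-(benzyloxy)-3-methoxyphenyl](hydroxy)methyl}oxolan-2-one
Conditions: NaBH4, MeOH, 0 °C (same pot as step 1); aq. NH4Cl
Reagents that add atoms: none
Why: Chemoselective aldehyde reduction; the new primary alcohol closes onto the methyl ester (lactonisation, loss of MeOH) and no stereocentre is touched (the C8 descriptor changes S to R by CIP only).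

Step 3
Reactants: 4
Product: 5 (4R)-4-{(R)-[4-(benzyloxy)-3-methoxyphenyl][(tert-butyldimethylsilyl)oxy]methyl}oxolan-2-one
Conditions: TBSCl, imidazole, DMAP (cat.), DMF, rt
Reagents that add atoms: TBSCl, CC(C)(C)[Si](C)(C)Cl
Why: Silyl ether formation blocks the C7 oxygen so it can neither ionise nor act as a nucleophile in step 6; no stereocentre is involved.

Step 4
Reactants: 5; 6 3,4-bis(benzyloxy)benzaldehyde
Product: 7 (3S,4R)-3-{[3,4-bis(benzyloxy)phenyl](hydroxy)methyl}-4-{(R)-[4-(benzyloxy)-3-methoxyphenyl][(tert-butyldimethylsilyl)oxy]methyl}oxolan-2-one (3,4-trans; mixture of C7' carbinol epimers)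
Conditions: LDA (1.1 equiv), THF, −78 °C; then 6, −78 °C; AcOH quench at −78 °C
Reagents that add atoms: none
Why: Lactone-enolate aldol; the aldehyde adds anti to the bulky C4 substituent, giving the trans lactone and setting C8'. The C7' epimer mixture is harmless because that centre is reset in step 6.

Step 5
Reactants: 7
Product: 8 (2R,3R)-2-{[3,4-bis(benzyloxy)phenyl](hydroxy)methyl}-3-{(R)-[4-(benzyloxy)-3-methoxyphenyl][(tert-butyldimethylsilyl)oxy]methyl}butane-1,4-diol (C7' epimers)
Conditions: LiAlH4, THF, 0 °C; Rochelle-salt work-up (no acid)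
Reagents that add atoms: none
Why: Hydride reduction of the lactone to the 1,4-diol; benzyl and TBS ethers are inert and C8/C8' are not epimerisable once the carbonyl is gone.

Step 6
Reactants: 8
Product: 9 [(2S,3R,4R)-2-[3,4-bis(benzyloxy)phenyl]-4-{(R)-[4-(benzyloxy)-3-methoxyphenyl][(tert-butyldimethylsilyl)oxy]methyl}oxolan-3-yl]methanol
Conditions: CSA (10 mol%), CH2Cl2, 0 °C, short reaction time; Et3N quench
Reagents that add atoms: none
Why: SN1 cycloetherification; the free, electron-rich C7' benzylic alcohol ionises and is trapped 5-exo by the C9 hydroxyl (the C9' hydroxyl could only give an oxetane, and C7–OTBS is inert). Both C7' epimers converge on the product with the aryl trans to the C8' CH2OH and to the C8 substituent, i.e. 7'S.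

Step 7
Reactants: 9
Product: 10 (R)-[4-(benzyloxy)-3-methoxyphenyl][(3R,4R,5S)-5-[3,4-bis(benzyloxy)phenyl]-4-(hydroxymethyl)oxolan-3-yl]methanol
Conditions: TBAF, THF, 0 °C to rt
Reagents that add atoms: none
Why: Fluoride desilylation under non-acidic conditions, so neither benzylic C–O centre can ionise or epimerise.

Step 8
Reactants: 10
Product: 11 4-[(2S,3R,4R)-4-[(R)-hydroxy(4-hydroxy-3-methoxyphenyl)methyl]-3-(hydroxymethyl)oxolan-2-yl]benzene-1,2-diol
Conditions: H2 (1 atm), 10% Pd/C, EtOAc–EtOH, rt, stopped as soon as debenzylation is complete; filtered under Ar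
Reagents that add atoms: none
Why: Hydrogenolysis of the three phenolic benzyl ethers is much faster under neutral conditions than cleavage of the benzylic C7–OH or C7'–O bonds, so the four stereocentres are untouched.

**Compound list**

1 | methyl 4-oxobutanoate | COC(=O)CCC=O | starting material
2 | 4-(benzyloxy)-3-methoxybenzaldehyde | COc1cc(C=O)ccc1OCc1ccccc1 | starting material
3 | methyl (3S,4R)-4-[4-(benzyloxy)-3-methoxyphenyl]-3-formyl-4-hydroxybutanoate | COc1cc([C@H](O)[C@@H](C=O)CC(=O)OC)ccc1OCc1ccccc1 | intermediate (not isolated)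
4 | (4R)-4-{(R)-[4-(benzyloxy)-3-methoxyphenyl](hydroxy)methyl}oxolan-2-one | COc1cc([C@H](O)[C@H]2COC(=O)C2)ccc1OCc1ccccc1 | intermediate
5 | 7-O-TBS ether of 4 | COc1cc([C@H](O[Si](C)(C)C(C)(C)C)[C@H]2COC(=O)C2)ccc1OCc1ccccc1 | intermediate
6 | 3,4-bis(benzyloxy)benzaldehyde | O=Cc1ccc(OCc2ccccc2)c(OCc2ccccc2)c1 | starting material
7 | (3S,4R)-trans aldol lactone, C7' epimer mixture | COc1cc([C@H](O[Si](C)(C)C(C)(C)C)[C@H]2COC(=O)[C@@H]2C(O)c2ccc(OCc3ccccc3)c(OCc3ccccc3)c2)ccc1OCc1ccccc1 | intermediate
8 | (2R,3R)-triol, C7' epimer mixture | COc1cc([C@H](O[Si](C)(C)C(C)(C)C)[C@@H](CO)[C@H](CO)C(O)c2ccc(OCc3ccccc3)c(OCc3ccccc3)c2)ccc1OCc1ccccc1 | intermediate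
9 | (2S,3R,4R)-oxolane, 7-OTBS, tri-O-benzyl | COc1cc([C@H](O[Si](C)(C)C(C)(C)C)[C@H]2CO[C@H](c3ccc(OCc4ccccc4)c(OCc4ccccc4)c3)[C@H]2CO)ccc1OCc1ccccc1 | intermediate
10 | tri-O-benzyl derivative of the target | COc1cc([C@H](O)[C@H]2CO[C@H](c3ccc(OCc4ccccc4)c(OCc4ccccc4)c3)[C@H]2CO)ccc1OCc1ccccc1 | intermediate
11 | 4-[(2S,3R,4R)-4-[(R)-hydroxy(4-hydroxy-3-methoxyphenyl)methyl]-3-(hydroxymethyl)oxolan-2-yl]benzene-1,2-diol | COc1cc([C@H](O)[C@H]2CO[C@H](c3ccc(O)c(O)c3)[C@H]2CO)ccc1O | target

**Totals**

- Total step count: 8 (steps 1 and 2 are run in one pot, so 7 isolations).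
- Longest linear sequence: 8 steps, from 1 and 2; compound 6 enters as a purchased reagent.

**Steps most likely to fail, with fallbacks**

1. Step 1. The proline cross-aldol may be sluggish with the electron-rich aldehyde 2, and homo-aldol of 1 may compete. Fallback: switch to auxiliary control, using an Evans MgCl2/Et3N/TMSCl anti-aldol of N-(4-methoxy-4-oxobutanoyl)-4-benzyloxazolidin-2-one with 2, then NaBH4 (THF–H2O) to remove the auxiliary and lactonise to the same lactone 4. The (R)-benzyl auxiliary is predicted on the chelated-enolate model; use its antipode if the sense proves opposite.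

2. Step 6. The acid may also ionise or desilylate C7–OTBS (leading to furofuran or C7 epimers), or the guaiacyl ring may attack the C7' cation to give an aryltetralin. Fallback: close the ring through a quinone methide instead. Use 3-(benzyloxy)-4-(TBS-oxy)benzaldehyde in step 4, unmask only the 4'-phenol after the LiAlH4 step (K2CO3/MeOH), and let the p-hydroxybenzyl alcohol cyclise by oxa-Michael addition at near-neutral pH. The 4-OBn/7-OTBS centre cannot form a quinone methide.

3. Step 8. Hydrogenolysis may over-reduce the benzylic C7–OH or open the ring at C7'–O. Fallback: change the phenol protecting groups to silyl ethers (TBS or TIPS on both aldehydes) so the endgame is a single buffered-fluoride global desilylation (TBAF/AcOH) with no hydrogenolysis; this also removes one step.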